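Time in these flasks is counted here in charges turned over.

| setting | beta | winter | summer |
|---|---|---|---|
| X | 0.33 M | 0.30 M | 0.15 M |
| G | 36 mM (held) | 36 mM (held) | 36 mM (held) |
| temperature | −20 °C |  |  |
| remark | run made earlier | at −20 °C until 12 min, from then on at 0 °C | at −20 °C throughout |
| time |  | 25 min | 25 min |

- beta (time / min: E / %, X / %): 0.417: 0, 94.2; 0.833: 0.8, 87.9; 1.33: 1.8, 82.1; 2.50: 5.7, 71.1; 5.00: 14.9, 52.2

(readings scatter by 0.5 percentage points)

- given per volume of solution although it is solid: X
- at the start none of X is in solution
- at the start none of G is in solution
- what has only dissolved of X counts as not reacted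
- the earlier runs do not show what temperature does; that part of a forecast is a guess

1. which one finishes higher in amount of E, in percent of the X charged ("neither" within 2 percentage points) (winter / summer / neither)
2. amount of E at the end, in percent of the X charged, winter
3. amount of E at the end, in percent of the X charged, summer

Between its last two readings, the beta run makes E at a rate of 0.0121 M min⁻¹, a value that carries the scatter. Let the turnover count N be this rate times the time, divided by the X charged: the number of charges that the beta rate would convert. For summer, N = 2.02. For winter, at the cold rate, N = 1.01, so summer has twice the count.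

The bound from above is the charge itself, 100 per cent of X. The bound from below assumes that the rate shrinks with the charge, so that the percent per minute stays as in beta. The straight line through those two readings then reaches 88.5% at 25 min.

The bracket tightens for summer, which could lose half of the beta rate and still turn over its charge once, so my reckoning sets it close to the upper bound. Winter has no such reserve at the cold rate, and its warm stretch after 12 min is a guess. Summer counts more turnovers than winter does at the cold rate, so my reckoning puts summer higher.

The forecast names winter, with 93% for winter and 82% for summer, the latter below the bracket, and says “Warming by 20 °C probably speeds the steps several-fold”. The flasks give 92.7% for winter and >99.9% for summer, so summer finishes higher.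

    X ⇌ L, rate k1*(cs1 - [L]) while solid is left; crystals form when [L] > cs1 (solubility = 0.190 M, k = 0.260 min⁻¹)
    L + Z → E (k = 26.0 L mol⁻¹ min⁻¹, Ea = 49.0 kJ mol⁻¹)
    Z → D (k = 0.110 min⁻¹, Ea = 75.0 kJ mol⁻¹)
    2 X → Q (k = 1.70 × 10⁻⁴ L mol⁻¹ min⁻¹, Ea = 54.0 kJ mol⁻¹)
    G ⇌ Z, rate k5*(csat - [Z]) (kL = 0.370 min⁻¹)
    (constants at −20 °C)

Summer, with N = 2.02, ends with X, its limiting reagent, at 0% and L at 0.0297%. Winter, with N = 1.01 at the cold rate, ends with L at 7.24%. The neighbouring flask is summer charged with 0.26 M of X, which gives N = 1.17, less than summer's count and more than winter's at the cold rate. The neighbouring flask ends at 95.6% of E, with 4.4% of its charged X still there, solid or dissolved.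

(The runs come from a simulation with constants of no real substance.)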